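**Retrosynthetic overview**
1. Target 22 ⇐ C8=C9 epoxidation, C6 4-methoxybenzoylation and C6 ketone reduction of the trans-fused five/seven ketone 17.
2. Key step: 17 ⇐ semipinacol 1,2-shift in the cis-decalin triol monomesylate 16 (C1 moves from C6 to C5): ring A contracts six → five, ring B expands six → seven.
3. Triol 15 ⇐ hydroxyl-directed syn-dihydroxylation of allylic alcohol 13 ⇐ angular ketol 8 (enol triflate route, C2 reduction and acetylation).
4. 8 ⇐ angular hydroxylation of adduct 6 ⇐ thymoquinone 4 + isoprene 5 (new asymmetric quinone Diels–Alder; ring B is built onto ring A).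
5. 4 ⇐ m-cresol + propene; aroyl unit ⇐ anisole. Ring order: ring A (from the arene) → ring B (Diels–Alder) → five/seven system by the shift.

Assumption: m-cresol, propene, isoprene and anisole are the commercial starting materials; everything else is a reagent.
Labels: carbons are C1–C10 as in the final bicycle. C1 = quaternary C bearing CH3; C2 = C–OAc; C3 = CH2; C4 = C(OH)(i-Pr); C5 = ring-fusion CH; C6 = C–O-aroyl; C7 = CH2; C8 = C(CH3) of the epoxide; C9 = CH of the epoxide; C10 = CH2. In the decalins, ring A is C1–C6 and ring B is C1, C6, C7–C10. β is the face of the C1 methyl, α the opposite face. Absolute configurations are those of the SMILES strings.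

**Step 1**
Reactants: 1 m-cresol (3-methylphenol); 2 propene
Product: 3 thymol (2-isopropyl-5-methylphenol)
Conditions: Al(OC6H4-3-CH3)3 (5 mol%, made from Al and 1), propene (20 bar), neat, 200 °C
Reagents that add atoms: none
Why: Aluminium phenoxide-catalysed ortho-alkylation of a phenol with an alkene (Kolka–Ecke type); the ortho position para to the methyl group is the less hindered one, which gives thymol.

**Step 2**
Reactants: 3 thymol
Product: 4 thymoquinone (2-isopropyl-5-methyl-1,4-benzoquinone)
Conditions: O2 (1 atm), Co(salen) (CoC16H14N2O2, divalent cobalt, 5 mol%), DMF, 25 °C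
Reagents that add atoms: dioxygen, O=O
Why: Cobalt–salen-catalysed aerobic oxidation of a phenol with a free para position to the p-quinone.

**Step 3**
Reactants: 4 thymoquinone; 5 isoprene
Product: 6 cis-fused adduct, 2-isopropyl-4a,7-dimethyl-4a,5,8,8a-tetrahydronaphthalene-1,4-dione (C1-CH3 and C6-H both β; C8 carries the methyl)
Conditions: confined chiral imidodiphosphorimidate Brønsted acid (BINOL-derived, N-triflyl, 3,3′-diaryl; 2 mol%; the antipode that gives 6), 5 (5 equiv), toluene, −60 °C
Reagents that add atoms: none
Why: Proposed new method: a chiral-Brønsted-acid-catalysed Diels–Alder of a 2,5-dialkyl-p-quinone with an unactivated diene. The acid hydrogen-bonds the C2 carbonyl, so the unsubstituted C6 becomes the most electrophilic carbon and the CH2 of isoprene next to its methyl carbon bonds there first ("para" orientation, methyl at C8). The second bond closes to the methyl-bearing C1 through an endo transition state inside the chiral pocket, setting C1 and C6 cis and in one absolute sense; the isopropyl-bearing double bond reacts more slowly because it would have to form a quaternary centre carrying isopropyl. Closest known reactions: oxazaborolidinium-catalysed enantioselective quinone Diels–Alder reactions with 2-silyloxydienes, and imidodiphosphorimidate-catalysed Diels–Alder reactions of enones and esters with simple dienes.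

**Step 4**
Reactants: 6 adduct
Product: 8 angular ketol (6 with a β-OH on C6; cis-fused, OH cis to the C1 methyl), via potassium dienolate 7 (not isolated)
Conditions: KN(SiMe3)2 (1.1 equiv), THF, −78 °C; then 2-(phenylsulfonyl)-3-phenyloxaziridine, −78 °C; AcOH quench
Reagents that add atoms: 2-(phenylsulfonyl)-3-phenyloxaziridine (Davis reagent), O=S(=O)(c1ccccc1)N1OC1c1ccccc1
Why: Davis enolate hydroxylation; C6–H is the only α-hydrogen of the ene-dione. The oxaziridine should attack the flat dienolate on the β face, away from ring B, which is folded under C6 on the α side (as in cis-angular alkylations next to an angular methyl), so the new OH ends cis to the C1 methyl.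

**Step 5**
Reactants: 8 ketol
Product: 10 enol triflate ketone (C2 ketone, C3H2, C4(i-Pr)=C5–OTf, C6 β-OH, C8=C9), via lithium enolate 9 (not isolated)
Conditions: LiBH(s-Bu)3 (1.2 equiv), THF, −78 °C; then PhNTf2, −78 → 0 °C; AcOH quench
Reagents that add atoms: N-phenyl-bis(trifluoromethanesulfonimide), O=S(=O)(N(c1ccccc1)S(=O)(=O)C(F)(F)F)C(F)(F)F
Why: Reductive enol triflation (1,4-reduction, then O-sulfonylation). Hydride adds to the unsubstituted β-carbon C3 because both carbonyls are flanked by fully substituted carbons and 1,2-attack is slow; the resulting C5 enolate is trapped regiospecifically, and no stereocentre is formed.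

**Step 6**
Reactants: 10 enol triflate ketone
Product: 11 alcohol (10 with C2 α-OH, trans to the C1 methyl)
Conditions: Me4NBH(OAc)3 (4 equiv), AcOH/MeCN 1:1, −20 °C
Reagents that add atoms: none
Why: Hydroxyl-directed Evans–Saksena reduction; the C6–OH (β to the C2 ketone) binds boron and delivers hydride to the β face, giving the 1,3-anti diol, i.e. C2–OH α.

**Step 7**
Reactants: 11 alcohol
Product: 12 acetate (C2 α-OAc, C5 enol triflate, C6 β-OH)
Conditions: Ac2O, pyridine, DMAP (10 mol%), CH2Cl2, 25 °C
Reagents that add atoms: acetic anhydride, CC(=O)OC(C)=O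
Why: DMAP-catalysed acetylation; only the secondary C2–OH reacts, the tertiary C6–OH does not.

**Step 8**
Reactants: 12 acetate
Product: 13 allylic alcohol (cis-decalin; C2 α-OAc, C4(i-Pr)=C5H, C6 β-OH, C8(CH3)=C9H)
Conditions: Pd(OAc)2 (5 mol%), PPh3 (10 mol%), HCO2H, n-Bu3N, DMF, 60 °C
Reagents that add atoms: none
Why: Palladium-catalysed formate hydrogenolysis of an enol triflate (oxidative addition of zerovalent palladium, hydride transfer from formate, reductive elimination). It leaves the C4=C5 bond in place next to the tertiary C6–OH, and with C2 already an acetate the double bond cannot move into conjugation.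

**Step 9**
Reactants: 13 allylic alcohol
Product: 15 triol (C4 β-OH/α-i-Pr, C5 β-OH, C6 β-OH, all cis to the C1 methyl; C2 α-OAc; C8=C9 intact), via cyclic osmate ester 14 (not isolated)
Conditions: OsO4 (1.05 equiv), TMEDA (1.1 equiv), CH2Cl2, −78 °C; then sat. aq. Na2SO3, THF, 25 °C
Reagents that add atoms: osmium tetroxide, O=[Os](=O)(=O)=O
Why: Donohoe hydroxyl-directed syn-dihydroxylation; OsO4·TMEDA is hydrogen-bonded by the allylic C6–OH and adds to the β (convex) face of C4=C5, setting C4 and C5. The C8=C9 bond has no allylic hydroxyl and should react more slowly.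

**Step 10**
Reactants: 15 triol
Product: 17 trans-fused bicyclo[5.3.0] ketone (C6 ketone; C5 α-H; C4 β-OH/α-i-Pr; C2 α-OAc; C1 β-CH3; C8=C9), via C5 mesylate 16 (not isolated)
Conditions: MsCl (1.2 equiv), Et3N (3 equiv), CH2Cl2, −20 °C; then THF, LiClO4 (2 equiv), 50 °C
Reagents that add atoms: none
Why: Semipinacol (pinacol-type) 1,2-shift of a cis-diol monosulfonate. In the chair with i-Pr, OAc and OMs equatorial, the C1–C6 bond is antiperiplanar to C5–OMs, so C1 migrates from C6 to C5 with inversion at C5 while C6 becomes the ketone; this puts C5–H trans to the C1 methyl. No antiperiplanar β-hydrogen is available for elimination, and the quaternary C1 should out-migrate the C3 methylene that the C4 oxygen could push.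

**Step 11**
Reactants: 17 ketone
Product: 18 diol monoacetate (17 with C6 α-OH)
Conditions: Me4NBH(OAc)3 (5 equiv), AcOH/MeCN 1:1, −20 °C
Reagents that add atoms: none
Why: Evans–Saksena directed reduction; the C4–OH (β) delivers hydride to the β face of the C6 ketone, giving the 1,3-anti diol with C6–OH α.

**Step 12**
Reactants: 19 anisole
Product: 20 4-methoxybenzoyl chloride
Conditions: (COCl)2 (2 equiv), AlCl3 (1.1 equiv), CH2Cl2, 0 °C; ice-water quench; distil
Reagents that add atoms: oxalyl chloride, O=C(Cl)C(Cl)=O
Why: Friedel–Crafts chlorocarbonylation with oxalyl chloride (the acylium loses CO), para to the methoxy group.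

**Step 13**
Reactants: 18 diol monoacetate; 20 4-methoxybenzoyl chloride
Product: 21 C6 4-methoxybenzoate (C2 α-OAc, C4 β-OH free, C8=C9)
Conditions: pyridine, DMAP (0.2 equiv), CH2Cl2, 40 °C
Reagents that add atoms: none
Why: Acyl chloride/DMAP esterification; the secondary C6–OH is acylated and the tertiary C4–OH is inert, with no stereocentre touched.

**Step 14**
Reactants: 21 ester
Product: 22 target (C8–C9 α-epoxide)
Conditions: mCPBA (1.2 equiv), NaHCO3, CH2Cl2, 0 °C
Reagents that add atoms: 3-chloroperoxybenzoic acid, O=C(OO)c1cccc(Cl)c1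
Why: Prilezhaev epoxidation of the only alkene; the peracid should add to the α face, opposite the axial C1 methyl, setting C8 and C9 as in the target.

**Compound list**
1 | m-cresol (3-methylphenol) | Cc1cccc(O)c1 | starting material
2 | propene | CC=C | starting material
3 | thymol (2-isopropyl-5-methylphenol) | Cc1ccc(C(C)C)c(O)c1 | intermediate
4 | thymoquinone (2-isopropyl-5-methyl-1,4-benzoquinone) | CC1=CC(=O)C(C(C)C)=CC1=O | intermediate
5 | isoprene | C=CC(C)=C | starting material
6 | cis-fused Diels–Alder adduct (C1-CH3 and C6-H β) | O=C1C=C(C(C)C)C(=O)[C@@H]2CC(C)=CC[C@]12C | intermediate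
7 | potassium C5-dienolate of 6 | O=C1C=C(C(C)C)C([O-])=C2CC(C)=CC[C@]12C.[K+] | intermediate
8 | angular ketol (C6 β-OH) | O=C1C=C(C(C)C)C(=O)[C@]2(O)CC(C)=CC[C@]12C | intermediate
9 | lithium C5-enolate after 1,4-reduction of 8 | O=C1CC(C(C)C)=C([O-])[C@]2(O)CC(C)=CC[C@]12C.[Li+] | intermediate
10 | C5 enol triflate, C2 ketone | O=C1CC(C(C)C)=C(OS(=O)(=O)C(F)(F)F)[C@]2(O)CC(C)=CC[C@]12C | intermediate
11 | C5 enol triflate, C2 α-alcohol | O[C@@H]1CC(C(C)C)=C(OS(=O)(=O)C(F)(F)F)[C@]2(O)CC(C)=CC[C@]12C | intermediate
12 | C5 enol triflate, C2 α-acetate | CC(=O)O[C@@H]1CC(C(C)C)=C(OS(=O)(=O)C(F)(F)F)[C@]2(O)CC(C)=CC[C@]12C | intermediate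
13 | tertiary allylic alcohol (C4=C5, C6 β-OH, C2 α-OAc) | CC(=O)O[C@@H]1CC(C(C)C)=C[C@]2(O)CC(C)=CC[C@]12C | intermediate
14 | cyclic C4,C5 osmate ester (hexavalent osmium) with TMEDA | CC(=O)O[C@@H]1C[C@@]3(C(C)C)O[Os](=O)(=O)O[C@H]3[C@]2(O)CC(C)=CC[C@]12C.CN(C)CCN(C)C | intermediate
15 | all-cis C4,C5,C6 triol, C2 α-acetate | CC(=O)O[C@@H]1C[C@](O)(C(C)C)[C@@H](O)[C@]2(O)CC(C)=CC[C@]12C | intermediate
16 | C5 mesylate of 15 | CC(=O)O[C@@H]1C[C@](O)(C(C)C)[C@@H](OS(C)(=O)=O)[C@]2(O)CC(C)=CC[C@]12C | intermediate
17 | trans-fused five/seven C6 ketone | O=C1CC(C)=CC[C@]2(C)[C@H](OC(C)=O)C[C@](O)(C(C)C)[C@@H]12 | intermediate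
18 | C6 α-alcohol (C4,C6-diol, C2 acetate) | O[C@@H]1CC(C)=CC[C@]2(C)[C@H](OC(C)=O)C[C@](O)(C(C)C)[C@@H]12 | intermediate
19 | anisole | COc1ccccc1 | starting material
20 | 4-methoxybenzoyl chloride | COc1ccc(C(Cl)=O)cc1 | intermediate
21 | C6 4-methoxybenzoate, C2 acetate, C8=C9 alkene | COc1ccc(C(=O)O[C@@H]2CC(C)=CC[C@]3(C)[C@H](OC(C)=O)C[C@](O)(C(C)C)[C@@H]23)cc1 | intermediate
22 | CNP0317703.1 (C2 α-OAc, C4 β-OH/α-i-Pr, C6 α-4-methoxybenzoate, C8,C9 α-epoxide) | COc1ccc(C(=O)O[C@@H]2C[C@]3(C)O[C@@H]3C[C@]3(C)[C@H](OC(C)=O)C[C@](O)(C(C)C)[C@@H]23)cc1 | target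

**Step count and risks**
Total: 14 steps. Longest linear sequence: 13 steps (steps 1–11, 13, 14); step 12 is a one-step side branch.

The three steps most likely to fail:

Step 3 (the proposed new Diels–Alder). Enantioselectivity, or the choice between the two quinone double bonds, may be poor. Fallback with known chemistry, setting out from 4 and 5: run the cycloaddition thermally (neat 5, sealed tube, 110 °C), which is the established para-selective reaction of 2,5-dialkyl-p-quinones at the less hindered substituted double bond. This gives racemic 6, that is 6 together with the enantiomer of 6 F1. The two are separated on a preparative chiral stationary phase, and the route resumes at 6.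

Step 4 (angular hydroxylation). The facial selectivity at C6 is the least certain stereochemical point of the route: if the oxidant enters anti to the C1 methyl, the trans-fused ketol forms, and that isomer cannot give the target. Fallback from 6: soft enolisation with TMSOTf/Et3N gives the trimethylsilyl dienol ether F2. Rubottom oxidation with dimethyldioxirane (1.0 equiv, acetone/CH2Cl2, −78 °C; the enol ether reacts before the C8=C9 bond) gives the α-silyloxy ketone F3 after silyl migration. Citric acid in methanol removes silicon and the route resumes at 8.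

Step 9 (directed dihydroxylation). OsO4 may also attack the C8=C9 bond. Fallback from 13: mask the more accessible C8=C9 bond as the trans-8,9-dibromide F4 (pyridinium tribromide, CH2Cl2, −78 °C). Dihydroxylate the remaining C4=C5 bond with OsO4·TMEDA as before to give the dibromo triol F5. Zinc dust in AcOH/THF then regenerates the alkene and the route resumes at 15.

**Further compounds**
F1 | step 3 | enantiomer of adduct 6 | O=C1C=C(C(C)C)C(=O)[C@H]2CC(C)=CC[C@@]12C
F2 | step 4 | trimethylsilyl C5-dienol ether of 6 | O=C1C=C(C(C)C)C(O[Si](C)(C)C)=C2CC(C)=CC[C@]12C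
F3 | step 4 | C6 β-trimethylsilyloxy ketone (silyl ether of 8) | O=C1C=C(C(C)C)C(=O)[C@]2(O[Si](C)(C)C)CC(C)=CC[C@]12C
F4 | step 9 | trans-8,9-dibromide of 13 | CC(=O)O[C@@H]1CC(C(C)C)=C[C@]2(O)C[C@](C)(Br)[C@@H](Br)C[C@]12C
F5 | step 9 | trans-8,9-dibromide of triol 15 | CC(=O)O[C@@H]1C[C@](O)(C(C)C)[C@@H](O)[C@]2(O)C[C@](C)(Br)[C@@H](Br)C[C@]12C
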